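## Retrosynthetic overview

1. Three bought pieces: (−)-β-caryophyllene 1 (cyclobutane, nine-membered ring, C1 and C9), benzaldehyde 2 and 2,4-diformylphloroglucinol 3 (aromatic ring with both CHO groups).
2. C1′–aryl bond: Knoevenagel condensation of 2 at the only free ring CH of 3, through carbinol 4, to o-quinone methide 5.
3. Key disconnection: the dihydropyran ring of target 6 (bonds O–C4 and C1′–C5) opens by retro hetero-Diels–Alder to 5 and the E C4=C5 alkene of 1.
4. Ring order: three rings are bought; the dihydropyran ring is the only ring formed, last, in the same pot as 5.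
5. Stereocentres: C1 and C9 are bought; C4 and C5 come from suprafacial addition to the exposed face of the E alkene; C1′ comes from the cycloaddition topology.

Assumption: 3 is bought as a catalogue compound and 1 is the natural (1R,9S) enantiomer; atom labels C1–C15 and C1′ follow caryophyllene numbering.

## Route

Step 1
Reactants: 1 (−)-β-caryophyllene; 2 benzaldehyde; 3 2,4-diformylphloroglucinol
Product: 6 (1R,4R,7S,11S,12R)-14,16-dihydroxy-1,5,5-trimethyl-8-methylidene-12-phenyl-19-oxatetracyclo[9.8.0.0^4,7.0^13,18]nonadeca-13,15,17-triene-15,17-dicarbaldehyde (target), via benzylic carbinol 4 (not isolated), via o-quinone methide 5 (not isolated)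
Conditions: TsOH·H2O (5 mol%), H2O, 100 °C, 16 h, vigorous stirring; 1 (3 equiv), 2 (1.5 equiv); SiO2 chromatography
Reagents that add atoms: none
Why: Knoevenagel condensation gives 5, which reacts in an inverse-electron-demand hetero-Diels–Alder cycloaddition with the strained, electron-rich E C4=C5 alkene of 1 (more reactive than the exocyclic alkene; oxygen goes to the tertiary C4), where suprafacial addition turns the E geometry into the trans ring fusion, the bought C1/C9 centres expose one alkene face in the dominant conformers (the face that also gives natural caryophyllene oxide) to set 4R,5S, and a transition state with phenyl outside and H-5 rather than CH2-6 under the heterodiene sets 1′R.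

Notes on step 1:
- 3 has a single unsubstituted ring carbon, so the condensation is regiospecific and 5 cannot be trapped at carbon by a second molecule of 3.
- The 1′-epimer and the 4,5-diastereomers from the minor conformer of 1 are the expected co-products and are removed by chromatography (preparative HPLC if needed).
- A realistic isolated yield of 6 is about 20–30%, assuming 6 is the main adduct as the topology argument predicts; I have not confirmed which epimer dominates.

## Compound list

```
1 | (−)-β-caryophyllene, (1R,4E,9S)-4,11,11-trimethyl-8-methylidenebicyclo[7.2.0]undec-4-ene | C=C1CC/C=C(C)/CC[C@@H]2[C@@H]1CC2(C)C | starting material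
2 | benzaldehyde | O=Cc1ccccc1 | starting material
3 | 2,4-diformylphloroglucinol, 2,4,6-trihydroxybenzene-1,3-dicarbaldehyde | O=Cc1c(O)cc(O)c(C=O)c1O | starting material
4 | benzylic carbinol, 2,4,6-trihydroxy-5-[hydroxy(phenyl)methyl]benzene-1,3-dicarbaldehyde (racemic) | O=Cc1c(O)c(C(O)c2ccccc2)c(O)c(C=O)c1O | intermediate
5 | o-quinone methide, 5-benzylidene-2,4-dihydroxy-6-oxocyclohexa-1,3-diene-1,3-dicarbaldehyde (interconverting tautomers) | O=CC1=C(O)C(=Cc2ccccc2)C(=O)C(C=O)=C1O | intermediate
6 | target, guajadial-type meroterpenoid: (1R,4R,7S,11S,12R)-14,16-dihydroxy-1,5,5-trimethyl-8-methylidene-12-phenyl-19-oxatetracyclo[9.8.0.0^4,7.0^13,18]nonadeca-13,15,17-triene-15,17-dicarbaldehyde; in caryophyllene numbering 1R,4R,5S,9S,1′R, with a 6,8-diformyl-5,7-dihydroxy-4-phenylchromane fused across C4–C5 (O on C4, C1′ on C5), 4-Me anti to H-5, H-1′ anti to H-5 | C=C1CC[C@H]2[C@H](c3ccccc3)c3c(O)c(C=O)c(O)c(C=O)c3O[C@]2(C)CC[C@@H]2[C@@H]1CC2(C)C | target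
```

## Step count and risks

Total step count: 1. Longest linear sequence: 1 step.

The route has only step 1, so it is the only step that can be ranked. Its risks are:
- acid-induced isomerisation or hydration of 1 in hot water;
- stalling at carbinol 4, or re-hydration of 5;
- competing cationic transannular cyclisation of 1 after attack on 5;
- a diastereomer mixture that is hard to separate.

Fallback for step 1: the fallback sets out from 3 and generates 5 without water or acid. Condensing 3 with 2 and morpholine (EtOH, 25 °C) gives the Mannich (Betti) base 2,4,6-trihydroxy-5-[morpholin-4-yl(phenyl)methyl]benzene-1,3-dicarbaldehyde F1, which is filtered off and dried. Heating F1 with 1 (3 equiv) in toluene at 110 °C releases morpholine by retro-Mannich elimination and forms 5 slowly at low concentration. The same hetero-Diels–Alder reaction then brings the fallback back to the route at 6.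

## Further compounds

```
F1 | step 1 | 2,4,6-trihydroxy-5-[morpholin-4-yl(phenyl)methyl]benzene-1,3-dicarbaldehyde (racemic) | O=Cc1c(O)c(C(N2CCOCC2)c2ccccc2)c(O)c(C=O)c1O
```
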